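Late in any of these runs, whatever has become target has come through intermediate B and met a fork there, so I reckon the fork first.

    substrate + partner → intermediate A (k1 = 6.78 M⁻¹ s⁻¹)
    second reagent + intermediate A → intermediate B (k2 = 21.9 M⁻¹ s⁻¹)
    third reagent + intermediate B → target (k3 = 49.1 M⁻¹ s⁻¹)
    intermediate B → side product (k4 = 0.0202 s⁻¹)
    intermediate B → decomposed reagent (k5 = 0.00228 s⁻¹)

common to all: partner 4.00 equiv; second reagent 1.50 equiv

|  | substrate | third reagent | remark | time |
|---|---|---|---|---|
| gamma | 0.50 mM | 0.900 equiv | a single well-mixed tank run continuously and read at steady state, 2.5 min in it on average |  |
| delta | 0.50 mM | 0.900 equiv | everything together in a closed stirred flask, run for 2.5 min | 2.5 min |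
| epsilon | 0.50 mM (fed, over 2.50 min) | 0.900 equiv | all but substrate at the start; substrate goes in evenly over 2.50 min, the run ends at 2.5 min | 2.5 min |
| eta | 0.50 mM | 0.900 equiv (fed, over 2.50 min) | a stirred flask in which third reagent is dosed at a steady rate over 2.50 min without added volume, worked up at 2.5 min | 2.5 min |

- the stated concentrations are those of everything mixed, before any reaction; amounts are the same in each set-up
- the feed brings no volume worth counting
- run time (delta): 2.5 min

- the set-up with the highest amount of target at the outlet or at the end, in percent of the substrate put in ("none" if the first two lie within 2 percentage points) (gamma / delta / epsilon / eta / none)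
- amount of target at the outlet or at the end, in percent of the substrate put in, gamma
- amount of target at the outlet or at the end, in percent of the substrate put in, delta
- amount of target at the outlet or at the end, in percent of the substrate put in, epsilon
- amount of target at the outlet or at the end, in percent of the substrate put in, eta

In delta, at the charges, step one runs pseudo-first-order at a = 0.0136 s⁻¹ and step two at b = 0.0164 s⁻¹. In delta at the charges, intermediate B goes at 0.0446 s⁻¹, faster than either, so I take it as settled (quasi-steady). What arrives then splits according to the trap share φ, the trapping rate over the trapping rate plus both first-order losses. With the full charge of third reagent, φ = 0.496.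

Let G be the part of the substrate that has passed step two by the end, at time t:

G = 1 − (b·exp(−at) − a·exp(−bt))/(b − a)

Reagents only fall in delta, so the charged rates give a ceiling:

G = 0.653, target below φG = 32.4%

For a floor, I take from each reagent the most that ceiling lets it lose. Step one has passed at most 0.869 of the substrate, which leaves:

a = 0.0106 s⁻¹, b = 0.00928 s⁻¹, φ = 0.386

G = 0.438, target about 16.9%

That floor takes intermediate B as quasi-steady, so it is an estimate and not a strict bound.

Eta has delta's upstream chain, but its third reagent is dosed evenly from nothing, so I count it at half the charge as a mean, which gives φ = 0.330, and I expect 0.665 of delta's target. Epsilon's substrate has on average half the run, and at that mean time G = 0.307, less than delta's ceiling value. I leave the tank unreckoned and commit to delta over eta and epsilon.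

The forecast says “The all-in flask therefore wins”, with 15.7% for gamma, 21.4% for delta, 10.2% for epsilon and 15.3% for eta.

The simulation gives 15.6% for gamma, 21.5% for delta, 9.75% for epsilon and 15.5% for eta, so delta stands highest. Delta's end holds target 21.5%, side product 22.5% and decomposed reagent 2.54%, so target's share of the three reads 0.462. Delta's neighbour with 0.360 equiv of third reagent starts at φ = 0.282. It ends with target 10.7%, side product 29.1% and decomposed reagent 3.29%, so target's share of the three reads 0.248.

The numbers of this flask are invented.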